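**Plan**

1. Ring numbering used here: C1 is the enolised carbonyl carbon next to the ring CH2 C6, C2 carries the acyl group, C3 is the ketone carbon, C4 the carbinol carbon. The retrosynthesis cuts first the exocyclic C2–acyl bond, then the two ring bonds C1–C6 and C3–C4, and in the side chain the 12,13-alkene.
2. Forward, the carbocycle is made first by a [3+3] union of dilithiated bis(1,3-dithian-2-yl)methane (C1–C2–C3) with 3-chloro-N-methoxy-N-methylpropanamide (C4–C5–C6). One flask closes C3–C4 by acylation and C1–C6 by alkylation.
3. Enabling feature: C1 and C3 are two acyl carbons on one carbon (C2), so both can be carried as dithiane acyl anions on a single CH2. The bridge C4–C5–C6 ends in an acyl-level carbon (C4) and a CH2 (C6), so it is a 1,3-bis-electrophile. The dithianes also keep the 1,2,4-trioxygenated six-membered ring from aromatising.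
4. Stereochemistry: the only stereocentre, C4 (S), comes from CBS reduction of the C4 ketone, with the neighbouring spiro-dithiane carbon as the large group.
5. The (12Z,14E)-dienoyl chain is made by a Z-selective Wittig reaction of (E)-but-2-enal. It is joined to C2 by O-acylation and O→C acyl migration after the dione is unmasked, and desilylation ends the route.

Key step: step 3

Remark: the target is drawn as one enol form of a 2-acylcyclohexane-1,3-dione; the tautomers interconvert freely, so the route aims at the triketone system with (S) configuration at the carbinol carbon.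

**Route**

Step 1
Reactants: 1 1,1,3,3-tetramethoxypropane; 2 propane-1,3-dithiol (two equivalents in all)
Product: 3 2,2'-methylenebis(1,3-dithiane)
Conditions: 2 (2.1 equiv), BF3·OEt2, AcOH, CHCl3, rt
Reagents that add atoms: propane-1,3-dithiol (the second equivalent of 2), SCCCS
Why: In this Lewis-acid-catalysed double transthioacetalisation each of the two dimethyl acetal ends of 1 takes up one molecule of the 1,3-dithiol, and the reaction should go to completion because two stable six-membered 1,3-dithianes form and four molecules of methanol are lost.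

Step 2
Reactants: 4 3-chloropropanoyl chloride; 5 N,O-dimethylhydroxylamine hydrochloride
Product: 6 3-chloro-N-methoxy-N-methylpropanamide
Conditions: pyridine, CH2Cl2, 0 °C
Reagents that add atoms: none
Why: Schotten–Baumann-type N-acylation of the hydroxylamine by the acid chloride with a weak base at 0 °C should give the Weinreb amide without loss of HCl from the β-chloro amide.

Step 3
Reactants: 3 2,2'-methylenebis(1,3-dithiane); 6 3-chloro-N-methoxy-N-methylpropanamide
Product: 10 cyclohexane-1,2,4-trione 2,4-bis(propane-1,3-diyl dithioketal) (cyclohexanone carrying spiro-1,3-dithiane rings at C2 and C4), via dilithio dianion 7 (not isolated), via open-chain lithium hemiaminal 8 (not isolated), via cyclic lithium hemiaminal 9 (not isolated)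
Conditions: n-BuLi (2.1 equiv), THF, −30 °C; then 6, −78 °C → 0 °C; aq. NH4Cl
Reagents that add atoms: none
Why: Two deprotonations give the 1,3-dilithio species in which both future ring carbonyl carbons (C1 and C3) are sulfur-stabilised acyl-anion carbons on the same CH2 (C2); one carbanion adds to the amide carbonyl (C3–C4 bond) to give an N,O-chelated tetrahedral lithium hemiaminal that does not collapse before work-up, and on warming the other carbanion displaces the primary chloride (C1–C6 bond). The closest known reaction types are the cyclisation of dilithiated bis(1,3-dithian-2-yl)alkanes with 1,3-dihalides (Corey–Seebach umpolung) and the acylation of 2-lithio-1,3-dithianes by Weinreb amides. The six-membered carbocycle closes in the 6-exo-tet mode (were alkylation to come first, closure would be a 6-exo-trig acylation leading to the same ketone). No stereocentre is formed, the product being an achiral ketone whose carbonyl carbon (C4) becomes the carbinol centre in step 4. The step needs C–C bond formation to outrun deprotonation of the amide α-CH2 with loss of chloride, and ring closure to outrun oligomerisation; addition at −78 °C, the non-collapsing hemiaminal (no enolisable ketone while a carbanion is still present) and the 1,3-spacing of the two carbanions that makes the second bond an intramolecular six-ring closure should secure this.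

Step 4
Reactants: 10 cyclohexane-1,2,4-trione 2,4-bis(propane-1,3-diyl dithioketal)
Product: 11 (S)-2,2:4,4-bis[propane-1,3-diylbis(sulfanediyl)]cyclohexan-1-ol (the (S)-alcohol from the ketone of 10)
Conditions: (R)-1-methyl-3,3-diphenyltetrahydro-1H,3H-pyrrolo[1,2-c][1,3,2]oxazaborole (0.2 equiv), BH3·SMe2, THF, −20 °C; MeOH quench, aq. work-up
Reagents that add atoms: none
Why: In this CBS (Corey–Bakshi–Shibata) reduction the ketone should bind to the boron of the (R)-oxazaborolidine–borane complex with its large flank, the quaternary dithioketal carbon, turned away from the catalyst, so that hydride is delivered to the face giving the (S)-carbinol (2-acyl-1,3-dithianes are established substrates of this kind), which sets the only stereocentre.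

Step 5
Reactants: 11 (S)-2,2:4,4-bis[propane-1,3-diylbis(sulfanediyl)]cyclohexan-1-ol
Product: 12 tert-butyldimethylsilyl ether of 11
Conditions: t-BuMe2SiOTf, 2,6-lutidine, CH2Cl2, −78 → 0 °C
Reagents that add atoms: tert-butyldimethylsilyl trifluoromethanesulfonate, CC(C)(C)[Si](C)(C)OS(=O)(=O)C(F)(F)F
Why: O-silylation of the hindered secondary alcohol with the silyl triflate and a hindered base should proceed without touching the thioketals and protects the hydroxyl through unmasking and acylation.

Step 6
Reactants: 12 tert-butyldimethylsilyl ether of 11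
Product: 13 (S)-4-[(tert-butyldimethylsilyl)oxy]cyclohexane-1,3-dione
Conditions: Hg(ClO4)2, CaCO3, THF/H2O, 0 °C
Reagents that add atoms: water (two molecules, one for each dithioketal), O
Why: Thiophilic divalent mercury should complex the dithiane sulfurs so that water hydrolyses both dithioketals (CaCO3 buffers the acid and spares the silyl ether), unmasking a 1,3-dione that cannot aromatise and whose C4 stereocentre lies off the enolisation path through C2.

Step 7
Reactants: 14 12-bromododecanoic acid
Product: 15 (11-carboxyundecyl)triphenylphosphonium bromide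
Conditions: PPh3, MeCN, reflux
Reagents that add atoms: triphenylphosphine, c1ccc(cc1)P(c1ccccc1)c1ccccc1
Why: SN2 quaternisation of triphenylphosphine by the primary bromide should give the phosphonium salt directly.

Step 8
Reactants: 15 (11-carboxyundecyl)triphenylphosphonium bromide; 16 (E)-but-2-enal
Product: 18 (12Z,14E)-hexadeca-12,14-dienoic acid, via carboxylate ylide 17 (not isolated)
Conditions: NaN(SiMe3)2 (2.1 equiv), THF, −78 °C; then 16, −78 °C → rt; aq. HCl
Reagents that add atoms: none
Why: In this Wittig reaction the lithium-free non-stabilised ylide should add to the (E)-enal under kinetic control through the cis-oxaphosphetane, making the new 12,13-double bond Z while the 14,15-E geometry of the enal is kept.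

Step 9
Reactants: 13 (S)-4-[(tert-butyldimethylsilyl)oxy]cyclohexane-1,3-dione; 18 (12Z,14E)-hexadeca-12,14-dienoic acid
Product: 20 (S)-4-[(tert-butyldimethylsilyl)oxy]-2-[(12Z,14E)-hexadeca-12,14-dienoyl]cyclohexane-1,3-dione, via enol ester 19 (not isolated)
Conditions: N,N'-dicyclohexylcarbodiimide, 4-(dimethylamino)pyridine (0.3 equiv), Et3N, CH2Cl2, rt
Reagents that add atoms: none
Why: Steglich O-acylation of the enolised dione followed by 4-(dimethylamino)pyridine-mediated O→C acyl migration should end at the chelated 2-acyl-1,3-dione as the thermodynamic sink whichever enol oxygen is acylated first, while the silyl ether keeps the C4 oxygen from being acylated.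

Step 10
Reactants: 20 (S)-4-[(tert-butyldimethylsilyl)oxy]-2-[(12Z,14E)-hexadeca-12,14-dienoyl]cyclohexane-1,3-dione
Product: 21 (S)-4-hydroxy-2-[(12Z,14E)-hexadeca-12,14-dienoyl]cyclohexane-1,3-dione (target, enol form as drawn)
Conditions: HF·pyridine, THF, 0 °C → rt
Reagents that add atoms: none
Why: Fluoride-driven cleavage of the Si–O bond under mildly acidic conditions should leave the (Z,E)-diene, the triketone and the C4 stereocentre untouched.

**Compound list**

1 | 1,1,3,3-tetramethoxypropane | COC(OC)CC(OC)OC | starting material
2 | propane-1,3-dithiol | SCCCS | starting material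
3 | 2,2'-methylenebis(1,3-dithiane) | C(C1SCCCS1)C1SCCCS1 | intermediate
4 | 3-chloropropanoyl chloride | ClCCC(Cl)=O | starting material
5 | N,O-dimethylhydroxylamine hydrochloride | CNOC.Cl | starting material
6 | 3-chloro-N-methoxy-N-methylpropanamide | CON(C)C(=O)CCCl | intermediate
7 | 2,2'-methylenebis(2-lithio-1,3-dithiane) (dilithio dianion) | [Li]C1(SCCCS1)CC1([Li])SCCCS1 | intermediate
8 | open-chain lithium hemiaminal: lithium alkoxide of the adduct of one carbanion of 7 with the amide carbonyl of 6, the second dithiane still lithiated | [Li]C1(SCCCS1)CC1(SCCCS1)C(O[Li])(CCCl)N(C)OC | intermediate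
9 | cyclic lithium hemiaminal: lithium 1-[methoxy(methyl)amino]cyclohexan-1-olate carrying spiro-1,3-dithianes at C2 and C4 | CON(C)C1(O[Li])CCC2(SCCCS2)CC13SCCCS3 | intermediate
10 | cyclohexane-1,2,4-trione 2,4-bis(propane-1,3-diyl dithioketal) | O=C1CCC2(SCCCS2)CC13SCCCS3 | intermediate
11 | (S)-2,2:4,4-bis[propane-1,3-diylbis(sulfanediyl)]cyclohexan-1-ol | O[C@H]1CCC2(SCCCS2)CC13SCCCS3 | intermediate
12 | tert-butyldimethylsilyl ether of 11 | CC(C)(C)[Si](C)(C)O[C@H]1CCC2(SCCCS2)CC13SCCCS3 | intermediate
13 | (S)-4-[(tert-butyldimethylsilyl)oxy]cyclohexane-1,3-dione | CC(C)(C)[Si](C)(C)O[C@H]1CCC(=O)CC1=O | intermediate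
14 | 12-bromododecanoic acid | OC(=O)CCCCCCCCCCCBr | starting material
15 | (11-carboxyundecyl)triphenylphosphonium bromide | OC(=O)CCCCCCCCCCC[P+](c1ccccc1)(c1ccccc1)c1ccccc1.[Br-] | intermediate
16 | (E)-but-2-enal | C/C=C/C=O | starting material
17 | sodium 12-(triphenyl-λ5-phosphanylidene)dodecanoate (carboxylate ylide) | [Na+].[O-]C(=O)CCCCCCCCCCC=P(c1ccccc1)(c1ccccc1)c1ccccc1 | intermediate
18 | (12Z,14E)-hexadeca-12,14-dienoic acid | C/C=C/C=C\CCCCCCCCCCC(=O)O | intermediate
19 | (S)-4-[(tert-butyldimethylsilyl)oxy]-3-oxocyclohex-1-en-1-yl (12Z,14E)-hexadeca-12,14-dienoate (enol ester) | C/C=C/C=C\CCCCCCCCCCC(=O)OC1=CC(=O)[C@@H](O[Si](C)(C)C(C)(C)C)CC1 | intermediate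
20 | (S)-4-[(tert-butyldimethylsilyl)oxy]-2-[(12Z,14E)-hexadeca-12,14-dienoyl]cyclohexane-1,3-dione | C/C=C/C=C\CCCCCCCCCCC(=O)C1=C(O)CC[C@H](O[Si](C)(C)C(C)(C)C)C1=O | intermediate
21 | (S)-4-hydroxy-2-[(12Z,14E)-hexadeca-12,14-dienoyl]cyclohexane-1,3-dione | C/C=C/C=C\CCCCCCCCCCC(=O)C1=C(O)CC[C@H](O)C1=O | target

**Step count and risks**

Total step count: 10. Longest linear sequence: 7 steps (steps 1, 3, 4, 5, 6, 9, 10).

Steps most likely to fail:

- **Step 3.** The second carbanion may be lost by proton transfer from the amide α-CH2 followed by elimination of chloride, or it may couple intermolecularly, so that the ring does not close. The fallback sets out from 3 and 6 and comes back at 12; it separates the two bond formations so that each carbanion meets only one electrophilic site. Metalation of 3 with one equivalent of n-BuLi (THF, −30 °C) and acylation with 6 at −78 °C should give, after work-up, the chloro ketone 3-chloro-1-{2-[(1,3-dithian-2-yl)methyl]-1,3-dithian-2-yl}propan-1-one F1. CBS reduction as in step 4 should give the chlorohydrin (S)-3-chloro-1-{2-[(1,3-dithian-2-yl)methyl]-1,3-dithian-2-yl}propan-1-ol F2. Silylation as in step 5 should give the silyl ether tert-butyl{(S)-3-chloro-1-{2-[(1,3-dithian-2-yl)methyl]-1,3-dithian-2-yl}propoxy}dimethylsilane F3. Metalation of the remaining dithiane C–H with n-BuLi (THF, −30 °C → rt) then closes the six-membered ring by intramolecular alkylation of the primary chloride (Corey–Seebach cycloalkylation) and gives 12.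

- **Step 6.** Hydrolysis of the second, more hindered dithioketal may stall, or the thiophilic metal may attack the freed acidic β-diketone at C2. The fallback sets out from 12 and comes back at 13; it removes sulfur before any free β-diketone exists. Oxidative transketalisation with PhI(OCOCF3)2 in MeOH should give the bis(dimethyl ketal) (S)-tert-butyl[(2,2,4,4-tetramethoxycyclohexyl)oxy]dimethylsilane F6. Mild aqueous acid (pyridinium p-toluenesulfonate, acetone/H2O) then hydrolyses both ketals to 13.

- **Step 4.** Facial selectivity may be poor, or borane held on the four sulfur atoms may reduce the ketone without the catalyst. The fallback sets out from 10 and comes back at 11; it replaces asymmetric reduction by resolution. NaBH4 (MeOH, 0 °C) should give the racemic alcohol rac-2,2:4,4-bis[propane-1,3-diylbis(sulfanediyl)]cyclohexan-1-ol F4. Esterification with (R)-2-methoxy-2-phenylacetic acid (N,N'-dicyclohexylcarbodiimide, 4-(dimethylamino)pyridine) and chromatographic separation of the diastereomers should give the ester of the (S)-alcohol, (S)-2,2:4,4-bis[propane-1,3-diylbis(sulfanediyl)]cyclohexyl (R)-2-methoxy-2-phenylacetate F5. Methanolysis (K2CO3, MeOH) returns 11.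

Further compounds
F1 | step 3 | 3-chloro-1-{2-[(1,3-dithian-2-yl)methyl]-1,3-dithian-2-yl}propan-1-one | O=C(CCCl)C1(CC2SCCCS2)SCCCS1
F2 | step 3 | (S)-3-chloro-1-{2-[(1,3-dithian-2-yl)methyl]-1,3-dithian-2-yl}propan-1-ol | ClCC[C@H](O)C1(CC2SCCCS2)SCCCS1
F3 | step 3 | tert-butyl{(S)-3-chloro-1-{2-[(1,3-dithian-2-yl)methyl]-1,3-dithian-2-yl}propoxy}dimethylsilane | ClCC[C@H](O[Si](C)(C)C(C)(C)C)C1(CC2SCCCS2)SCCCS1
F4 | step 4 | rac-2,2:4,4-bis[propane-1,3-diylbis(sulfanediyl)]cyclohexan-1-ol | OC1CCC2(SCCCS2)CC13SCCCS3
F5 | step 4 | (S)-2,2:4,4-bis[propane-1,3-diylbis(sulfanediyl)]cyclohexyl (R)-2-methoxy-2-phenylacetate | CO[C@H](c1ccccc1)C(=O)O[C@H]1CCC2(SCCCS2)CC13SCCCS3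
F6 | step 6 | (S)-tert-butyl[(2,2,4,4-tetramethoxycyclohexyl)oxy]dimethylsilane | CC(C)(C)[Si](C)(C)O[C@H]1CCC(OC)(OC)CC1(OC)OC
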